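# Proposed synthesis of CNP0159814.2 by benzocyclobutene opening and intramolecular Diels–Alder closure of rings A and B

Abietane numbering is used throughout, also for the atoms of open-chain precursors: ring A is C1–C5 and C10, ring B is C5–C10, ring C is the arene C8, C9, C11–C14; C18 is the methyl and C19 the carboxyl carbon on C4; C20 is the carbon on C10.

## The problem

The target 33 is a 7-oxoabieta-8,11,13-triene in which the C19 carboxyl on C4 is lactonised onto the C20 oxymethylene on C10. The six-membered lactone therefore bridges two axial bonds on one face of a trans-fused A/B system. Three contiguous stereocentres, C4, C5 and C10, two of them quaternary and none bearing a heteroatom, must be set in one enantiomeric series. C5 and C10 are ring-fusion atoms and are best created together with the rings. C4 is the only centre that can be made beforehand in an open chain by asymmetric catalysis; it cannot epimerise, and through a chair-like tether it can dictate the other two. C19 and C20 both sit on quaternary carbons at different oxidation levels, so they must differ in kind (nitrile against ester) and not merely in accessibility. Ring C is an 11,14-hydroquinone methylated at O12, sensitive to air and to every oxidant the route needs, so it must be unveiled last; the lactone excludes organolithium reagents and LiAlH4 late on, and a C7 ketone would not survive the hydride that adjusts C20. The enabling feature is that ring B is fused to the arene at C8–C9 with both benzylic carbons, C7 and the quaternary C10, in the ring and the methine C5 next to C10. C7 and C10 can thus be the termini of an o-quinodimethane, C5=C6 a vinyl group on the quaternary C4, and the C1–C3 chain between C10 and C4 becomes ring A.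

## Retrosynthesis

**Arene oxidation level (33 ⇒ 31 ⇒ 30).** The C11–O bond is cut first. Hydroquinone 33 is traced through quinone 32 to the 14-phenol 31, whose para position C11 is free, and 31 to the 12,14-dimethoxy ketone 30 by removal of one O-methyl group. Carrying free phenols or a quinone through ring construction would require protecting groups that survive chromium and hydride reagents; two methyl ethers do this without extra steps. The forward reactions must distinguish the two methyl ethers, which the C7 carbonyl allows by chelation, and must oxidise only at C11.

**C7 carbonyl (30 ⇒ 29).** The C7=O bond is cut back to a C–H oxidation of lactone 29. Bringing the oxygen in earlier would require an oxygenated benzocyclobutene and would expose a ketone to the C20 reduction. C7 is the only benzylic methylene of 29 and is activated by the para (C12) and ortho (C14) methoxy groups.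

**Lactone (29 ⇒ 27 ⇒ 26).** The acyl–oxygen bond C19–O is cut, C19 is traced to a nitrile and C20 to a methyl ester (nitrile ester 26, via alcohol 27). Cutting the alkyl–oxygen bond C20–O instead would require a displacement at a neopentyl carbon. Nitrile and ester are orthogonal towards LiBH4, and the nitrile is both the electrophile for a Pinner-type ring closure and the smallest possible group on C4, which the key step exploits. The forward reactions need only the 1,3-diaxial arrangement of the two carbons.

**Rings A and B (26 ⇒ 24, via 25).** The bonds C5–C10 and C6–C7 are cut together. This removes both rings and both fusion stereocentres at once and leaves the benzocyclobutene 24, whose only stereocentre of consequence is C4. Stepwise alternatives (ring B by acylation at C8, ring A by alkylation) would have to set C5 and C10 in separate operations. The forward reaction must give the trans fusion and place the C4 nitrile syn to the C10 ester.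

**C1–C10 bond (24 ⇒ 14 + 22).** Enolate alkylation joins the benzocyclobutene ester 14 to the iodide 22 and makes the route convergent. Cutting C3–C4 instead would mean creating the C4 stereocentre late, in the presence of the strained ring. The new C10 centre needs no control because it becomes planar on ring opening.

**Four-membered ring (14 ⇒ 12 ⇒ 10).** The aryl–carbon bond C9–C10 is cut by an aryne ring closure of a nitrile-stabilised carbanion. The nitrile of 12 is then exchanged for the ester of 14 so that C20 and C19 remain distinguishable. The aryne C9≡C11 can arise from a bromide on either carbon. C11 is ortho and para to the two methoxy groups and is reached by direct bromination, whereas C9 is meta to both, so the bromide is placed on C11 (nitrile 10).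

**Arene (10 ⇒ 9 ⇒ 7 + 8; 7 ⇒ 6 ⇒ 5 ⇒ 4 ⇒ 1 + 2).** The C7–C8 side chain comes from olefination of aldehyde 7 with phosphonate 8 and conjugate reduction of 9. Bromine, formyl and isopropyl groups are introduced in that reverse order onto 1,3-dimethoxybenzene 1. The resorcinol pattern directs each substitution: lithiation between the oxygens (acetone 2 supplies the isopropyl carbons), then formylation and bromination at the two positions ortho/para to them.

**Side chain (22 ⇒ 21 ⇒ 20 ⇒ 19 ⇒ 17 ⇒ 15 + 16).** The C3–C4 bond is cut by a catalytic asymmetric Michael addition of ethyl 2-cyanopropanoate 15 to acrolein 16, a well-developed way to an α-methyl-α-cyano quaternary centre. The ester carbon becomes C5 and the aldehyde carbon C1. Closing the reduced adduct to lactone 19 and reducing it to lactol 20 differentiates the two termini without a protecting group. Methylenation then liberates the vinyl group and the C1 alcohol of 21 in one operation.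

## Roads not taken

**Alternative 1:** The C20–O bond is cut, so the lactone would come from hydroxylation of the angular methyl of 13-isopropylpodocarpic acid A1. A cytochrome P450 of the abietane C20-oxidase family, expressed in yeast with its reductase, would do this, and the new alcohol would close onto the C19 acid to give the 12-hydroxy lactone A2. Its merits are considerable: C4, C5 and C10 come from the chiral pool with no stereochemical risk, no ring has to be built, and an unactivated methyl group is oxidised for which no short chemical equivalent exists. In step count to a tricyclic lactone this road is clearly better than the chosen one. Its weak points are the enzyme and the arene. These oxidases evolved for substrates with a geminal dimethyl group at C4 and typically carry C20 on to the acid; here a C19 carboxylate must be accepted and lactonisation must outrun further oxidation. Neither can be argued from structure. A2 also lacks oxygen at C7, C11 and C14, and C14 is meta to the C12 oxygen, so no phenol-directed oxidation reaches it. The chosen plan is longer, but every bond-forming event has chemical precedent and the 12,14-dioxygenation is present from the first intermediate.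

**Alternative 2:** The bonds C4–C5 and C1–C10 are cut. 2-Propenyllithium would add to C5 of the chiral 1-naphthyl oxazoline A3, and the aza-enolate would be alkylated at C10 by a 3-iodopropyl silyl ether to give the dihydronaphthalene A4. The merits are auxiliary control of C5 and C10 in one operation with trans addition, C20 at carboxyl level, and a C6=C7 alkene as a handle for the C7 oxygen. In reliability of the C5/C10 configuration it is likely superior to the moderate 1,3-relay of the chosen plan. However, no ring is closed. Ring A must still be formed at C3–C4 while C4 becomes a quaternary stereocentre bearing a carboxyl carbon that the 2-propenyl group does not supply. An oxazoline on a quaternary carbon is notoriously hard to hydrolyse or reduce. The tetrasubstituted, electron-rich naphthalene A3 is itself a multistep target. The chosen plan offers two rings and two bonds in one step with C4 and its carboxyl carbon already in place.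

**Alternative 3:** The C6–C7 bond is cut. Photoexcited (Bu4N)4W10O32 would abstract the formyl hydrogen of the aryl aldehyde A5, the aroyl radical would add to the terminal carbon of the exocyclic C5=C6 methylene, and the C5 radical would take a hydrogen atom back to give the keto lactone A6. A6 is identical with compound 30 of the present route, so the endgame would be shared. The merits are real: ring B and the C7 ketone arrive together, catalytically and without chromium, and hydrogen return to C5 from the face opposite the lactone bridge should favour the trans fusion. In that one operation it is better than the chosen plan, which needs a separate benzylic oxidation. The difficulty moves into A5, a bridged bicyclic lactone with two quaternary stereocentres, one carrying a di-ortho-substituted aryl group, which needs its own enantioselective construction without a ring-forming event to help. Decatungstate also abstracts from methoxy, isopropyl and OCH2 hydrogens, and the C5 configuration rests on a single hydrogen-atom transfer. The chosen plan builds the aryl-bearing quaternary C10 and both rings from simple pieces under control of one stereocentre.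

Key step: step 15

## Route

Assumption: the cupreidine-derived catalyst of step 9 is taken to deliver the (R)-adduct 17; should its sense of induction be the opposite, the cupreine-derived pseudoenantiomer is used and nothing else changes.

Step 1
Reactants: 1 1,3-dimethoxybenzene; 2 acetone
Product: 4 2-(2,6-dimethoxyphenyl)propan-2-ol, via 2,6-dimethoxyphenyllithium 3 (not isolated)
Conditions: n-BuLi, THF, 0 °C to rt; then 2, −78 °C to rt; H2O
Reagents that add atoms: none
Why: Directed ortho-lithiation at the position between the two methoxy groups, then 1,2-addition of the aryllithium to acetone; no other ring position competes.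

Step 2
Reactants: 4 2-(2,6-dimethoxyphenyl)propan-2-ol
Product: 5 1,3-dimethoxy-2-(propan-2-yl)benzene
Conditions: Et3SiH, CF3CO2H, CH2Cl2, 0 °C to rt
Reagents that add atoms: none
Why: Ionic hydrogenation: the tertiary benzylic alcohol ionises to a cation stabilised by two ortho methoxy groups and is reduced by the silane; any isopropenyl arene formed by elimination re-enters through the same cation.

Step 3
Reactants: 5 1,3-dimethoxy-2-(propan-2-yl)benzene
Product: 6 2,4-dimethoxy-3-(propan-2-yl)benzaldehyde
Conditions: Cl2CHOMe, TiCl4, CH2Cl2, 0 °C; H2O
Reagents that add atoms: dichloromethyl methyl ether, COC(Cl)Cl; water, O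
Why: Rieche formylation at one of the two equivalent positions ortho to one methoxy group and para to the other; the remaining position is meta to both and unreactive.

Step 4
Reactants: 6 2,4-dimethoxy-3-(propan-2-yl)benzaldehyde
Product: 7 5-bromo-2,4-dimethoxy-3-(propan-2-yl)benzaldehyde
Conditions: NBS, MeCN, rt, dark
Reagents that add atoms: N-bromosuccinimide, O=C1CCC(=O)N1Br
Why: Electrophilic aromatic bromination at the one remaining position that is ortho/para to the methoxy groups and meta to the formyl group; this carbon is C11 of the later skeleton.

Step 5
Reactants: 7 5-bromo-2,4-dimethoxy-3-(propan-2-yl)benzaldehyde; 8 diethyl (cyanomethyl)phosphonate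
Product: 9 (2E)-3-[5-bromo-2,4-dimethoxy-3-(propan-2-yl)phenyl]prop-2-enenitrile
Conditions: t-BuOK, THF, 0 °C to rt
Reagents that add atoms: none
Why: Horner–Wadsworth–Emmons olefination; the alkene geometry is of no consequence because the double bond is reduced in the next step.

Step 6
Reactants: 9 (2E)-3-[5-bromo-2,4-dimethoxy-3-(propan-2-yl)phenyl]prop-2-enenitrile
Product: 10 3-[5-bromo-2,4-dimethoxy-3-(propan-2-yl)phenyl]propanenitrile
Conditions: NaBH4, pyridine/MeOH, reflux
Reagents that add atoms: none
Why: Conjugate hydride reduction of a β-aryl acrylonitrile; aryl bromide, ethers and the nitrile are inert to NaBH4.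

Step 7
Reactants: 10 3-[5-bromo-2,4-dimethoxy-3-(propan-2-yl)phenyl]propanenitrile
Product: 12 rac-2,4-dimethoxy-3-(propan-2-yl)bicyclo[4.2.0]octa-1,3,5-triene-7-carbonitrile, via cyano-stabilised aryne carbanion 11 (not isolated)
Conditions: NaNH2 (4 equiv), liq. NH3, −33 °C; NH4Cl
Reagents that add atoms: none
Why: Aryne ring closure of a bromoarylpropanenitrile: NaNH2 forms the α-cyano carbanion and eliminates HBr using the only hydrogen ortho to bromine; the carbanion adds to the nearer aryne carbon, which is also the one meta to the flanking methoxy group, closing the four-membered ring.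

Step 8
Reactants: 12 rac-2,4-dimethoxy-3-(propan-2-yl)bicyclo[4.2.0]octa-1,3,5-triene-7-carbonitrile
Product: 14 methyl rac-2,4-dimethoxy-3-(propan-2-yl)bicyclo[4.2.0]octa-1,3,5-triene-7-carboxylate, via methyl imidate hydrochloride 13 (not isolated)
Conditions: HCl (g), MeOH, 0 °C to rt; then H2O
Reagents that add atoms: methanol, CO; water, O
Why: Pinner reaction of a secondary nitrile to the imidate salt and hydrolysis to the methyl ester; this makes C20 the only hydride-reducible carboxyl carbon of the later tricycle.

Step 9
Reactants: 15 ethyl 2-cyanopropanoate; 16 acrolein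
Product: 17 ethyl (2R)-2-cyano-2-methyl-5-oxopentanoate
Conditions: 9-O-(9-phenanthryl)cupreidine (10 mol %), CH2Cl2, −25 °C
Reagents that add atoms: none
Why: Bifunctional cinchona-alkaloid-catalysed Michael addition: the quinuclidine nitrogen deprotonates the α-cyano ester and the 6'-hydroxyl activates acrolein, so the C3–C4 bond forms within a chiral ion pair and sets the quaternary C4 centre, which cannot epimerise afterwards.

Step 10
Reactants: 17 ethyl (2R)-2-cyano-2-methyl-5-oxopentanoate
Product: 19 (3R)-3-methyl-2-oxooxane-3-carbonitrile, via hydroxy ester 18 (not isolated)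
Conditions: NaBH4 (0.4 equiv), EtOH, −20 °C; AcOH; then TsOH·H2O (cat.), PhMe, 60 °C
Reagents that add atoms: none
Why: NaBH4 reduces the aldehyde much faster than the ester or nitrile at low temperature; acid-catalysed transesterification then closes the δ-lactone, helped by the geminal substitution, and ties up the C1 oxygen without a protecting group.

Step 11
Reactants: 19 (3R)-3-methyl-2-oxooxane-3-carbonitrile
Product: 20 (3R)-2-hydroxy-3-methyloxane-3-carbonitrile (lactol, both anomers)
Conditions: i-Bu2AlH (1.1 equiv), CH2Cl2, −78 °C; aq. potassium sodium tartrate
Reagents that add atoms: none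
Why: Partial reduction of a lactone to the lactol through a tetrahedral aluminate that is stable at −78 °C; the cyano-activated lactone carbonyl should react ahead of the hindered tertiary nitrile.

Step 12
Reactants: 20 (3R)-2-hydroxy-3-methyloxane-3-carbonitrile
Product: 21 (2S)-2-ethenyl-5-hydroxy-2-methylpentanenitrile
Conditions: Ph3PCH3Br (2.6 equiv), t-BuOK (2.5 equiv), THF, 0 °C to rt
Reagents that add atoms: methyltriphenylphosphonium bromide, C[P+](c1ccccc1)(c1ccccc1)c1ccccc1.[Br-]
Why: Wittig methylenation of a lactol through its open hydroxy-aldehyde form; the aldehyde carbon has no α-hydrogen, so neither enolisation nor epimerisation can occur (the descriptor changes only because the priorities change).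

Step 13
Reactants: 21 (2S)-2-ethenyl-5-hydroxy-2-methylpentanenitrile
Product: 22 (2S)-2-ethenyl-5-iodo-2-methylpentanenitrile
Conditions: I2, PPh3, imidazole, CH2Cl2, 0 °C
Reagents that add atoms: iodine, II
Why: Appel-type iodination of an unhindered primary alcohol by SN2 displacement of the oxyphosphonium group.

Step 14
Reactants: 14 methyl rac-2,4-dimethoxy-3-(propan-2-yl)bicyclo[4.2.0]octa-1,3,5-triene-7-carboxylate; 22 (2S)-2-ethenyl-5-iodo-2-methylpentanenitrile
Product: 24 methyl 7-[(4S)-4-cyano-4-methylhex-5-en-1-yl]-2,4-dimethoxy-3-(propan-2-yl)bicyclo[4.2.0]octa-1,3,5-triene-7-carboxylate (both C7 epimers), via lithium enolate 23 (not isolated)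
Conditions: LDA (1.1 equiv), THF, −78 °C; then 22, DMPU, −78 to 0 °C
Reagents that add atoms: none
Why: C-alkylation of an ester enolate with a primary iodide forms C1–C10; the iodide has no acidic hydrogen, and both epimers at the new centre are used because that carbon becomes planar in the next step.

Step 15
Reactants: 24 methyl 7-[(4S)-4-cyano-4-methylhex-5-en-1-yl]-2,4-dimethoxy-3-(propan-2-yl)bicyclo[4.2.0]octa-1,3,5-triene-7-carboxylate
Product: 26 methyl (4S,5S,10R)-4-cyano-12,14-dimethoxy-19-norabieta-8,11,13-trien-20-oate (nitrile on C4 and ester on C10 both axial on the same face, H-5 on the opposite face, trans A/B), via o-quinodimethane 25 (not isolated)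
Conditions: 1,2-Cl2C6H4 (0.01 M), 180 °C, Ar
Reagents that add atoms: none
Why: Heating opens the cyclobutene by a conrotatory 4π electrocyclic reaction to the o-quinodimethane 25 (C7=C8 and C9=C10), in which the bulkier tether turns outward and the ester inward; the two rotamers interconvert by reclosure and the inward ester has no hydrogen to lose by 1,5-shift. The diene is then captured by the tethered C5=C6 vinyl group in an intramolecular [4+2] cycloaddition that restores the arene, which is why an unactivated alkene suffices. The closest known reaction type is the thermolysis of 1,1-disubstituted benzocyclobutenes bearing a hex-5-enyl chain and a cyano or alkoxycarbonyl group, which gives trans-fused octahydrophenanthrenes with an angular carboxyl-level substituent. Ring B closes as the new cyclohexene of the cycloaddition itself (C6–C7 and C5–C10 formed suprafacially on both partners). Ring A closes as the four-atom tether C1–C4 between the diene terminus C10 and the dienophile carbon C5, the fused mode of a type 1 intramolecular Diels–Alder reaction. C5 and C10 are formed together: their relative configuration follows from the exo transition state with a chair-shaped tether, and their absolute configuration is relayed from C4, because the chair with the slim nitrile axial and syn to the developing axial ester avoids the 1,3-diaxial methyl/ester contact of the alternative chair. The step needs exo over endo selectivity, secured by the quaternary diene terminus and the chair tether, and nitrile-axial over methyl-axial facial selectivity, secured by the difference in size between cyano and methyl reinforced by the syn-axial ester. Regiochemistry is fixed by the tether length.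

Step 16
Reactants: 26 methyl (4S,5S,10R)-4-cyano-12,14-dimethoxy-19-norabieta-8,11,13-trien-20-oate
Product: 27 (4S,5S,10R)-20-hydroxy-12,14-dimethoxy-19-norabieta-8,11,13-triene-4-carbonitrile
Conditions: LiBH4, THF/MeOH, 50 °C
Reagents that add atoms: none
Why: LiBH4 reduces esters but not nitriles; lithium coordination to the ester carbonyl lets hydride reach the hindered axial ester, and any alkoxide that adds to the neighbouring nitrile only anticipates the next step.

Step 17
Reactants: 27 (4S,5S,10R)-20-hydroxy-12,14-dimethoxy-19-norabieta-8,11,13-triene-4-carbonitrile
Product: 29 (4S,5R,10R)-12,14-dimethoxyabieta-8,11,13-trien-19,20-olide, via iminolactone hydrochloride 28 (not isolated)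
Conditions: HCl (4 M in dioxane), CH2Cl2, 0 °C to rt; then H2O, THF, 50 °C
Reagents that add atoms: water, O
Why: Intramolecular Pinner reaction: the C20 hydroxyl, held 1,3-diaxial to the protonated nitrile, closes the six-membered cyclic imidate, which water hydrolyses to the lactone. Only the diastereomer with nitrile and hydroxymethyl syn can cyclise, so any C4-epimeric material from step 15 is left behind as an easily separated hydroxy nitrile.

Step 18
Reactants: 29 (4S,5R,10R)-12,14-dimethoxyabieta-8,11,13-trien-19,20-olide
Product: 30 (4S,5R,10R)-12,14-dimethoxy-7-oxoabieta-8,11,13-trien-19,20-olide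
Conditions: CrO3, AcOH/H2O, 20 °C
Reagents that add atoms: chromium trioxide, O=[Cr](=O)=O
Why: Benzylic oxidation by hexavalent chromium at C7, the only benzylic methylene, activated by the para (C12) and ortho (C14) methoxy groups; the isopropyl methine is shielded by its two flanking methoxy groups and the lactone is inert.

Step 19
Reactants: 30 (4S,5R,10R)-12,14-dimethoxy-7-oxoabieta-8,11,13-trien-19,20-olide
Product: 31 (4S,5R,10R)-14-hydroxy-12-methoxy-7-oxoabieta-8,11,13-trien-19,20-olide
Conditions: BCl3, CH2Cl2, −78 to 0 °C; aq. NaHCO3
Reagents that add atoms: none
Why: Chelation-controlled ether cleavage: BCl3 bridges the C7 carbonyl and the C14 methoxy oxygen in a six-membered chelate and cleaves only that methyl ether; the C12 ether and the lactone remain.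

Step 20
Reactants: 31 (4S,5R,10R)-14-hydroxy-12-methoxy-7-oxoabieta-8,11,13-trien-19,20-olide
Product: 33 (4S,5R,10R)-11,14-dihydroxy-12-methoxy-7-oxoabieta-8,11,13-trien-19,20-olide (CNP0159814.2), via 11,14-quinone 32 (not isolated)
Conditions: (KSO3)2NO (2.5 equiv), KH2PO4, acetone/H2O, rt; then Na2S2O4, H2O, rt, Ar
Reagents that add atoms: potassium nitrosodisulfonate, [K+].[K+].[O]N(S(=O)(=O)[O-])S(=O)(=O)[O-]
Why: Teuber oxidation: two equivalents of the nitroxyl radical salt convert the phenol into the para-quinone at the free C11 position. Dithionite then reduces the quinone to the hydroquinone in the same flask, so the electrophilic quinone is not handled and the air-sensitive target is formed last.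

## Compound list

1 | 1,3-dimethoxybenzene | COc1cccc(OC)c1 | starting material
2 | acetone | CC(C)=O | starting material
3 | 2,6-dimethoxyphenyllithium | [Li]c1c(OC)cccc1OC | intermediate
4 | 2-(2,6-dimethoxyphenyl)propan-2-ol | COc1cccc(OC)c1C(C)(C)O | intermediate
5 | 1,3-dimethoxy-2-(propan-2-yl)benzene | COc1cccc(OC)c1C(C)C | intermediate
6 | 2,4-dimethoxy-3-(propan-2-yl)benzaldehyde | COc1ccc(C=O)c(OC)c1C(C)C | intermediate
7 | 5-bromo-2,4-dimethoxy-3-(propan-2-yl)benzaldehyde | COc1c(Br)cc(C=O)c(OC)c1C(C)C | intermediate
8 | diethyl (cyanomethyl)phosphonate | CCOP(=O)(CC#N)OCC | starting material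
9 | (2E)-3-[5-bromo-2,4-dimethoxy-3-(propan-2-yl)phenyl]prop-2-enenitrile | COc1c(Br)cc(/C=C/C#N)c(OC)c1C(C)C | intermediate
10 | 3-[5-bromo-2,4-dimethoxy-3-(propan-2-yl)phenyl]propanenitrile | COc1c(Br)cc(CCC#N)c(OC)c1C(C)C | intermediate
11 | sodium salt of the α-cyano carbanion of 3-[2,4-dimethoxy-3-(propan-2-yl)-5,6-didehydrophenyl]propanenitrile (aryne) | [Na+].N#C[CH-]CC1=C(OC)C(C(C)C)=C(OC)C#C1 | intermediate
12 | rac-2,4-dimethoxy-3-(propan-2-yl)bicyclo[4.2.0]octa-1,3,5-triene-7-carbonitrile | COc1cc2c(c(OC)c1C(C)C)CC2C#N | intermediate
13 | methyl rac-2,4-dimethoxy-3-(propan-2-yl)bicyclo[4.2.0]octa-1,3,5-triene-7-carboximidate hydrochloride | COc1cc2c(c(OC)c1C(C)C)CC2C(=[NH2+])OC.[Cl-] | intermediate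
14 | methyl rac-2,4-dimethoxy-3-(propan-2-yl)bicyclo[4.2.0]octa-1,3,5-triene-7-carboxylate | COc1cc2c(c(OC)c1C(C)C)CC2C(=O)OC | intermediate
15 | ethyl 2-cyanopropanoate | CCOC(=O)C(C)C#N | starting material
16 | acrolein (prop-2-enal) | C=CC=O | starting material
17 | ethyl (2R)-2-cyano-2-methyl-5-oxopentanoate | O=CCC[C@@](C)(C(=O)OCC)C#N | intermediate
18 | ethyl (2R)-2-cyano-5-hydroxy-2-methylpentanoate | OCCC[C@@](C)(C(=O)OCC)C#N | intermediate
19 | (3R)-3-methyl-2-oxooxane-3-carbonitrile | O=C1OCCC[C@]1(C)C#N | intermediate
20 | (3R)-2-hydroxy-3-methyloxane-3-carbonitrile (both anomers) | OC1OCCC[C@]1(C)C#N | intermediate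
21 | (2S)-2-ethenyl-5-hydroxy-2-methylpentanenitrile | OCCC[C@@](C)(C=C)C#N | intermediate
22 | (2S)-2-ethenyl-5-iodo-2-methylpentanenitrile | ICCC[C@@](C)(C=C)C#N | intermediate
23 | lithium enolate of 14 | [Li+].COC([O-])=C1Cc2c1cc(OC)c(C(C)C)c2OC | intermediate
24 | methyl 7-[(4S)-4-cyano-4-methylhex-5-en-1-yl]-2,4-dimethoxy-3-(propan-2-yl)bicyclo[4.2.0]octa-1,3,5-triene-7-carboxylate (both C7 epimers) | COc1cc2c(c(OC)c1C(C)C)CC2(C(=O)OC)CCC[C@@](C)(C=C)C#N | intermediate
25 | o-quinodimethane from 24 (exocyclic C7=C8 and C9=C10; tether outward, ester inward) | COC(=O)/C(CCC[C@@](C)(C=C)C#N)=C1/C=C(OC)C(C(C)C)=C(OC)C1=C | intermediate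
26 | methyl (4S,5S,10R)-4-cyano-12,14-dimethoxy-19-norabieta-8,11,13-trien-20-oate | COc1cc2c(c(OC)c1C(C)C)CC[C@@H]1[C@]2(C(=O)OC)CCC[C@]1(C)C#N | intermediate
27 | (4S,5S,10R)-20-hydroxy-12,14-dimethoxy-19-norabieta-8,11,13-triene-4-carbonitrile | COc1cc2c(c(OC)c1C(C)C)CC[C@@H]1[C@]2(CO)CCC[C@]1(C)C#N | intermediate
28 | (4S,5R,10R)-19-imino-12,14-dimethoxy-19,20-epoxyabieta-8,11,13-triene hydrochloride (cyclic imidate) | COc1cc2c(c(OC)c1C(C)C)CC[C@@H]1[C@]23CCC[C@]1(C)C(=[NH2+])OC3.[Cl-] | intermediate
29 | (4S,5R,10R)-12,14-dimethoxyabieta-8,11,13-trien-19,20-olide | COc1cc2c(c(OC)c1C(C)C)CC[C@@H]1[C@]23CCC[C@]1(C)C(=O)OC3 | intermediate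
30 | (4S,5R,10R)-12,14-dimethoxy-7-oxoabieta-8,11,13-trien-19,20-olide | COc1cc2c(c(OC)c1C(C)C)C(=O)C[C@@H]1[C@]23CCC[C@]1(C)C(=O)OC3 | intermediate
31 | (4S,5R,10R)-14-hydroxy-12-methoxy-7-oxoabieta-8,11,13-trien-19,20-olide | COc1cc2c(c(O)c1C(C)C)C(=O)C[C@@H]1[C@]23CCC[C@]1(C)C(=O)OC3 | intermediate
32 | (4S,5R,10R)-12-methoxy-7,11,14-trioxoabieta-8,12-dien-19,20-olide | COC1=C(C(C)C)C(=O)C(C(=O)C[C@@H]3[C@]24CCC[C@]3(C)C(=O)OC4)=C2C1=O | intermediate
33 | (4S,5R,10R)-11,14-dihydroxy-12-methoxy-7-oxoabieta-8,11,13-trien-19,20-olide (CNP0159814.2) | COc1c(O)c2c(c(O)c1C(C)C)C(=O)C[C@@H]1[C@]23CCC[C@]1(C)C(=O)OC3 | target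

## Step count and least certain steps

Total: 20 steps. Longest linear sequence: 15 steps (steps 1–8 and 14–20); the side chain (steps 9–13) joins at step 14.

**Step 15 (key step).** Two processes may erode it. The first is incomplete discrimination between the nitrile-axial and methyl-axial chairs, since the preference is of moderate size at 180 °C. The second is loss of the diene through 1,5-hydrogen shift from the rotamer with the tether inward, or through dimerisation, because the neopentyl, unactivated vinyl group is a slow trap. The wrong facial isomer is purged at step 17, but it costs material. The fallback activates the dienophile with a traceless group. From 24, radical addition of PhSeSO2Ph to the vinyl group (AIBN, benzene, 80 °C) should give the β-phenylselanyl sulfone F1. Oxidation with H2O2 and syn-elimination of the selenoxide, for which only C6 offers a hydrogen, gives the (E)-vinyl sulfone F2. Thermolysis as in step 15 then captures the diene much faster and gives the 6-phenylsulfonyl tricycle F3. Na(Hg) with Na2HPO4 in MeOH removes the sulfone and the route is rejoined at 26.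

**Step 9.** The nucleophile carries only a methyl group to distinguish its faces, so the enantioselectivity may be insufficient, and acrolein may oligomerise under base. The fallback forms the same quaternary centre by alkylation. From 15, allylation with allyl bromide under asymmetric phase-transfer catalysis (chiral N-spiro binaphthyl quaternary ammonium bromide, CsOH·H2O, toluene, −20 °C) gives ethyl (2R)-2-cyano-2-methylpent-4-enoate F4. Hydroboration with 9-BBN and oxidation with NaBO3 gives the hydroxy ester 18, which lactonises as in step 10, and the route is rejoined at 19.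

**Step 11.** Hydride may also attack the nitrile, or the lactol aluminate may collapse and be reduced further to the diol. The fallback accepts full reduction and differentiates the two alcohols by hindrance. From 19, NaBH4 in EtOH at rt gives (2R)-5-hydroxy-2-(hydroxymethyl)-2-methylpentanenitrile F5. TBSCl and imidazole at −20 °C silylate the unhindered hydroxyl to give the silyl ether F6. Dess–Martin periodinane oxidises the neopentyl alcohol to the aldehyde F7. Wittig methylenation gives the silyl-protected alkene F8, and Bu4NF returns to 21.

**Step 16.** Hydride delivery to the axial neopentyl ester flanked by the arene may be so slow that forcing conditions begin to attack the nitrile. The fallback reduces both groups and re-oxidises. From 26, excess i-Bu2AlH (toluene, −78 to 0 °C) followed by aqueous acid gives the C20 alcohol and the C19 aldehyde, which close to the lactol (4S,5R,10R)-12,14-dimethoxy-19,20-epoxyabieta-8,11,13-trien-19-ol F9. Oxidation with Ag2CO3 on Celite gives 29, so step 17 is bypassed.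

**Step 20.** The phenol is hydrogen-bonded to the C7 carbonyl and deactivated by it, so hydrogen abstraction by the nitroxyl radical may be slow and side-chain oxidation may intervene. The fallback is the Elbs persulfate oxidation, which is known to hydroxylate o-acylphenols at the para position. From 31, K2S2O8 in aqueous NaOH (the lactone opens reversibly to the hydroxy carboxylate) followed by neutralisation gives the potassium 11-sulfate F10. Warm aqueous HCl cleaves the sulfate ester, re-closes the lactone and gives 33 directly.

## Further compounds

F1 | step 15 | methyl 7-[4-cyano-4-methyl-5-(phenylselanyl)-6-(phenylsulfonyl)hexyl]-2,4-dimethoxy-3-(propan-2-yl)bicyclo[4.2.0]octa-1,3,5-triene-7-carboxylate (nitrile-bearing carbon configured as in 24) | COc1cc2c(c(OC)c1C(C)C)CC2(C(=O)OC)CCC[C@@](C)(C([Se]c1ccccc1)CS(=O)(=O)c1ccccc1)C#N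
F2 | step 15 | methyl 7-[(5E)-4-cyano-4-methyl-6-(phenylsulfonyl)hex-5-en-1-yl]-2,4-dimethoxy-3-(propan-2-yl)bicyclo[4.2.0]octa-1,3,5-triene-7-carboxylate (nitrile-bearing carbon configured as in 24) | COc1cc2c(c(OC)c1C(C)C)CC2(C(=O)OC)CCC[C@@](C)(/C=C/S(=O)(=O)c1ccccc1)C#N
F3 | step 15 | methyl 4-cyano-12,14-dimethoxy-6-(phenylsulfonyl)-19-norabieta-8,11,13-trien-20-oate (C4, C5, C10 configured as in 26; C6 epimers) | COc1cc2c(c(OC)c1C(C)C)CC(S(=O)(=O)c1ccccc1)[C@@H]1[C@]2(C(=O)OC)CCC[C@]1(C)C#N
F4 | step 9 | ethyl (2R)-2-cyano-2-methylpent-4-enoate | C=CC[C@@](C)(C(=O)OCC)C#N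
F5 | step 11 | (2R)-5-hydroxy-2-(hydroxymethyl)-2-methylpentanenitrile | OCCC[C@@](C)(CO)C#N
F6 | step 11 | (2R)-5-[(tert-butyldimethylsilyl)oxy]-2-(hydroxymethyl)-2-methylpentanenitrile | CC(C)(C)[Si](C)(C)OCCC[C@@](C)(CO)C#N
F7 | step 11 | (2R)-5-[(tert-butyldimethylsilyl)oxy]-2-formyl-2-methylpentanenitrile | CC(C)(C)[Si](C)(C)OCCC[C@@](C)(C=O)C#N
F8 | step 11 | (2S)-5-[(tert-butyldimethylsilyl)oxy]-2-ethenyl-2-methylpentanenitrile | CC(C)(C)[Si](C)(C)OCCC[C@@](C)(C=C)C#N
F9 | step 16 | (4S,5R,10R)-12,14-dimethoxy-19,20-epoxyabieta-8,11,13-trien-19-ol (lactol of 29, both anomers) | COc1cc2c(c(OC)c1C(C)C)CC[C@@H]1[C@]23CCC[C@]1(C)C(O)OC3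
F10 | step 20 | potassium (4S,5R,10R)-14-hydroxy-12-methoxy-7-oxoabieta-8,11,13-trien-19,20-olid-11-yl sulfate | COc1c(OS(=O)(=O)[O-])c2c(c(O)c1C(C)C)C(=O)C[C@@H]1[C@]23CCC[C@]1(C)C(=O)OC3.[K+]
A1 | alternative 1 | 13-isopropylpodocarpic acid (12-hydroxyabieta-8,11,13-trien-19-oic acid) | Oc1cc2c(cc1C(C)C)CC[C@@H]1[C@]2(C)CCC[C@]1(C)C(=O)O
A2 | alternative 1 | 12-hydroxyabieta-8,11,13-trien-19,20-olide | Oc1cc2c(cc1C(C)C)CC[C@@H]1[C@]23CCC[C@]1(C)C(=O)OC3
A3 | alternative 2 | (4R)-4-tert-butyl-2-[5,7-dimethoxy-6-(propan-2-yl)naphthalen-1-yl]-4,5-dihydro-1,3-oxazole | COc1cc2c(C3=N[C@H](C(C)(C)C)CO3)cccc2c(OC)c1C(C)C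
A4 | alternative 2 | 1,2-dihydronaphthalene adduct (oxazoline carbon C20 and 3-silyloxypropyl chain on C10, 2-propenyl on C5) | COc1cc2c(c(OC)c1C(C)C)C=C[C@@H](C(C)=C)[C@]2(C1=N[C@H](C(C)(C)C)CO1)CCCO[Si](C)(C)C(C)(C)C
A5 | alternative 3 | 2-formyl-3,5-dimethoxy-4-(propan-2-yl)phenyl bridged lactone with exocyclic C5=C6 methylene (6,7-seco aldehyde of A6) | COc1cc(c(C=O)c(OC)c1C(C)C)[C@]23CCC[C@](C)(C(=O)OC2)C3=C
A6 | alternative 3 | 12,14-dimethoxy-7-oxoabieta-8,11,13-trien-19,20-olide (identical with 30) | COc1cc2c(c(OC)c1C(C)C)C(=O)C[C@@H]1[C@]23CCC[C@]1(C)C(=O)OC3
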